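**Strategy**

Everything rests on reading ring B as a cyclohexene formed by a [4+2] cycloaddition that makes the ring-fusion bond C5–C10 and the bond C8–C9, with ring A (C1–C4 including the gem-dimethyl carbon C4, plus C5 and the quaternary C10) acting as the tether between diene and dienophile. One catalytic asymmetric intramolecular Diels–Alder reaction of an acyclic E,E,E-trienal thus closes both rings, sets C5 and C10 (and, for the time being, C8 and C9) and leaves a C11 aldehyde as the handle for the side chain. The precursor is a β-methyl enal linked through a four-carbon chain to a penta-1,3-dienyl unit; afterwards C6=C7 is moved to C7=C8 and farnesyl is joined to C11.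

Key step: step 8

**Remarks on the chemistry (assumptions)**

- Drimane numbering is used for all bicyclic compounds (C11 is the carbon on C9; β is the face of the C10 methyl group).
- The cyclisation substrate is a 2,8,10-trienal: four tether atoms separate dienophile and diene (the 1,7,9-decatriene pattern), which is the arrangement that leads to a decalin and not a hydrindane.
- The antipode of the oxazaborolidine in step 8 is chosen from the accepted binding model for 2-enals, under which the (R)-catalyst should expose the Si face of C9; the sense is to be confirmed at sulfone 19 (crystallography, sulfur as anomalous scatterer), and the (S)-catalyst is used if it proves opposite.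
- Compounds 1, 2, 8 and 20 and the catalyst components are taken as purchasable.

**Route**

Step 1
Reactants: 1 2-methylpropanenitrile (isobutyronitrile); 2 (5-chloropent-1-yn-1-yl)trimethylsilane
Product: 4 2,2-dimethyl-7-(trimethylsilyl)hept-6-ynenitrile, via 2-lithio-2-methylpropanenitrile 3 (not isolated)
Conditions: LiN(iPr)2 (1.2 equiv), THF, −78 °C; then 2, DMPU, −78 °C → rt
Reagents that add atoms: none
Why: Alkylation of a metalated nitrile: the small, strongly nucleophilic tertiary carbanion 3 displaces the primary chloride by SN2 (DMPU accelerates it), the silyl cap keeping the alkyne from being deprotonated; no stereocentre is formed.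

Step 2
Reactants: 4 2,2-dimethyl-7-(trimethylsilyl)hept-6-ynenitrile
Product: 6 2,2-dimethyl-7-(trimethylsilyl)hept-6-ynal, via N-aluminoimine 5 (not isolated)
Conditions: iBu2AlH (1.3 equiv), CH2Cl2, −78 → −20 °C; then aq. potassium sodium tartrate, rt
Reagents that add atoms: water, O
Why: Partial reduction of a nitrile with iBu2AlH: a single hydride transfer gives the N-aluminoimine 5, which resists further reduction at low temperature and is hydrolysed to the aldehyde on work-up, while the silylalkyne is untouched.

Step 3
Reactants: 6 2,2-dimethyl-7-(trimethylsilyl)hept-6-ynal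
Product: 7 [(7E)-8-iodo-6,6-dimethyloct-7-en-1-yn-1-yl]trimethylsilane
Conditions: CrCl2 (6 equiv), CHI3 (2 equiv), THF, 0 °C → rt
Reagents that add atoms: iodoform, IC(I)I
Why: Takai olefination: the geminal dichromium species formed from CHI3 and CrCl2 adds to the aldehyde and eliminates with the iodine anti to the bulky quaternary carbon, so the E-iodoalkene should strongly predominate.

Step 4
Reactants: 7 [(7E)-8-iodo-6,6-dimethyloct-7-en-1-yn-1-yl]trimethylsilane; 8 (E)-prop-1-en-1-ylboronic acid
Product: 9 trimethyl[(7E,9E)-6,6-dimethylundeca-7,9-dien-1-yn-1-yl]silane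
Conditions: Pd(PPh3)4 (5 mol%), K3PO4 (aq.), THF, rt → 40 °C
Reagents that add atoms: none
Why: Suzuki–Miyaura coupling of an alkenyl iodide with an alkenylboronic acid proceeds with retention of geometry at both partners, so the E-iodide and the E-boronic acid should give the E,E-diene as a single isomer, and the mild phosphate base leaves the silylalkyne in place.

Step 5
Reactants: 9 trimethyl[(7E,9E)-6,6-dimethylundeca-7,9-dien-1-yn-1-yl]silane
Product: 10 (7E,9E)-6,6-dimethylundeca-7,9-dien-1-yne
Conditions: K2CO3 (0.2 equiv), MeOH, rt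
Reagents that add atoms: none
Why: Base-catalysed methanolysis of the C(sp)–Si bond (protodesilylation) liberates the terminal alkyne without affecting the diene.

Step 6
Reactants: 10 (7E,9E)-6,6-dimethylundeca-7,9-dien-1-yne
Product: 13 (2E,8E,10E)-3,7,7-trimethyldodeca-2,8,10-trien-1-ol, via alkenyldimethylalane 11 (not isolated), via lithium alkenylalanate 12 (not isolated)
Conditions: Me3Al (2.5 equiv), Cp2ZrCl2 (0.25 equiv), CH2Cl2, 0 °C → rt; volatiles removed; n-BuLi (1.1 equiv), THF–hexane, −30 °C; (CH2O)n (3 equiv), rt; aq. potassium sodium tartrate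
Reagents that add atoms: trimethylaluminium, C[Al](C)C; paraformaldehyde (formaldehyde units), C=O
Why: Negishi zirconium-catalysed carboalumination delivers methyl and aluminium syn across the terminal alkyne with aluminium at the terminus, which fixes the E-trisubstituted alkene, and the alanate 12 is then hydroxymethylated by formaldehyde with retention of geometry; the internal, disubstituted alkenes of the diene are not carbometalated under these conditions.

Step 7
Reactants: 13 (2E,8E,10E)-3,7,7-trimethyldodeca-2,8,10-trien-1-ol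
Product: 14 (2E,8E,10E)-3,7,7-trimethyldodeca-2,8,10-trienal
Conditions: MnO2 (activated, 15 equiv), CH2Cl2, rt
Reagents that add atoms: none
Why: Selective oxidation of the allylic alcohol by activated MnO2 under neutral, heterogeneous conditions should give the E-enal without isomerisation of the trisubstituted alkene or attack on the diene.

Step 8
Reactants: 14 (2E,8E,10E)-3,7,7-trimethyldodeca-2,8,10-trienal
Product: 15 (5S,8S,9S,10S)-drim-6-en-11-al (trans-fused; 8β-methyl; 9β-formyl)
Conditions: (R)-tetrahydro-1-(2-methylphenyl)-3,3-diphenyl-1H,3H-pyrrolo[1,2-c][1,3,2]oxazaborole (20 mol%), Tf2NH (18 mol%), CH2Cl2, −40 → 0 °C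
Reagents that add atoms: none
Why: The N-protonated oxazaborolidine binds the formyl oxygen at boron (reinforced by a formyl C–H···O contact), lowers the LUMO of the s-trans E-enal and screens one face of C9=C10, and the tethered diene then adds in a concerted, asynchronous [4+2] cycloaddition. The closest known reaction type is the chiral-Lewis-acid-catalysed intramolecular Diels–Alder reaction of 2,8,10-trienals to trans-fused octalin aldehydes, of which this β-methyl enal is a demanding member. Ring B closes by the cycloaddition proper (diene C5=C6–C7=C8 plus dienophile C9=C10, new σ bonds C5–C10 and C8–C9), and ring A closes at the same moment as the fused six-membered ring because the tether C1–C4 already links C5 with C10. C5 and C10 are fixed by the catalyst-selected enal face together with the endo transition state (formyl under the diene, tether anti, chair-like tether), which gives the trans ring fusion; C9 follows from the E-geometry of the enal (formyl cis to the C10 methyl) and C8 from the E-geometry of the terminal diene alkene (8β-methyl). The step needs enantioface selectivity, secured by the catalyst, and endo/trans selectivity, secured by the terminally activated E-dienophile, while the gem-dimethyl group at C4 favours the folded reactive conformer and helps to offset the low reactivity of the β,β-disubstituted dienophile. Only C5 and C10 have to be right at this point, since C8 disappears in step 12 and the equatorial 9β-substituent is the thermodynamically preferred one.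

Step 9
Reactants: 15 (5S,8S,9S,10S)-drim-6-en-11-al
Product: 16 (5S,8S,9S,10S)-drim-6-en-11-ol
Conditions: NaBH4, MeOH, 0 °C
Reagents that add atoms: none
Why: Hydride reduction of the aldehyde (NaBH4) gives the primary alcohol and removes the only epimerisable position before the later steps; no stereocentre is formed or changed.

Step 10
Reactants: 16 (5S,8S,9S,10S)-drim-6-en-11-ol
Product: 17 (5S,8S,9S,10S)-11-(phenylsulfanyl)drim-6-ene
Conditions: PhSSPh (1.5 equiv), n-Bu3P (1.5 equiv), pyridine, rt → 50 °C
Reagents that add atoms: diphenyl disulfide, c1ccccc1SSc1ccccc1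
Why: Mitsunobu-type thioetherification: Bu3P and PhSSPh convert the primary alcohol into an alkoxyphosphonium ion that thiolate displaces by SN2 at C11, the C6=C7 alkene being too remote to participate; no stereocentre is involved.

Step 11
Reactants: 17 (5S,8S,9S,10S)-11-(phenylsulfanyl)drim-6-ene
Product: 18 (5S,8S,9S,10S)-11-(phenylsulfonyl)drim-6-ene
Conditions: H2O2 (30% aq., 3 equiv), (NH4)6Mo7O24·4H2O (10 mol%), EtOH, 0 °C → rt
Reagents that add atoms: hydrogen peroxide, OO
Why: Molybdate-catalysed peroxide oxidation takes the sulfide through the sulfoxide to the sulfone and is chemoselective for sulfur over an isolated, disubstituted alkene.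

Step 12
Reactants: 18 (5S,8S,9S,10S)-11-(phenylsulfonyl)drim-6-ene
Product: 19 (5S,9S,10S)-11-(phenylsulfonyl)drim-7-ene
Conditions: RuHCl(CO)(PPh3)3 (5 mol%), toluene, 100 °C
Reagents that add atoms: none
Why: Ruthenium hydride alkene isomerisation by reversible hydrometalation/β-hydride elimination: Ru–H should add to the open α face of C6=C7 with the metal at C7 (C6 is screened by the equatorial methyl at C4) and eliminate the cis 8α-hydrogen, giving the trisubstituted C7=C8 alkene with relief of the 1,3-diaxial 8β-Me/10-Me interaction, while further migration would need a tertiary alkylruthenium at C8 and should be slow; C8 ceases to be a stereocentre and C5, C9 and C10 are untouched.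

Step 13
Reactants: 19 (5S,9S,10S)-11-(phenylsulfonyl)drim-7-ene; 20 (2E,6E)-farnesyl bromide
Product: 22 (5S,9S,10S)-11-(phenylsulfonyl)-11-[(2E,6E)-farnesyl]drim-7-ene (C11 epimers), via lithiated sulfone 21 (not isolated)
Conditions: n-BuLi (1.05 equiv), THF, −78 °C; then 20 (1.1 equiv), −78 → −20 °C
Reagents that add atoms: none
Why: Alkylation of an α-sulfonyl carbanion (Julia-type sulfone coupling): 21 attacks the primary allylic bromide at C1 by SN2, so the E,E-geometry of the farnesyl unit is retained, and the new stereocentre at C11 is of no consequence because the sulfonyl group is removed in step 14.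

Step 14
Reactants: 22 (5S,9S,10S)-11-(phenylsulfonyl)-11-[(2E,6E)-farnesyl]drim-7-ene
Product: 23 (5S,9S,10S)-11-[(2E,6E)-farnesyl]drim-7-ene (the target, CNP0141177.1)
Conditions: Na/Hg (5% Na), Na2HPO4, MeOH–THF, −20 °C → rt
Reagents that add atoms: none
Why: Reductive desulfonylation with sodium amalgam: electron transfer cleaves the C11–S bond and the resulting carbanion is protonated by methanol, and since the sulfone is not allylic no alkene migration or loss of E-geometry is expected; the three stereocentres C5, C9 and C10 are unaffected.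

**Compound list**

1 | 2-methylpropanenitrile (isobutyronitrile) | CC(C)C#N | starting material
2 | (5-chloropent-1-yn-1-yl)trimethylsilane | C[Si](C)(C)C#CCCCCl | starting material
3 | 2-lithio-2-methylpropanenitrile | [Li]C(C)(C)C#N | intermediate
4 | 2,2-dimethyl-7-(trimethylsilyl)hept-6-ynenitrile | C[Si](C)(C)C#CCCCC(C)(C)C#N | intermediate
5 | N-(diisobutylalumino)imine of aldehyde 6 | C[Si](C)(C)C#CCCCC(C)(C)C=N[Al](CC(C)C)CC(C)C | intermediate
6 | 2,2-dimethyl-7-(trimethylsilyl)hept-6-ynal | C[Si](C)(C)C#CCCCC(C)(C)C=O | intermediate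
7 | [(7E)-8-iodo-6,6-dimethyloct-7-en-1-yn-1-yl]trimethylsilane | C[Si](C)(C)C#CCCCC(C)(C)/C=C/I | intermediate
8 | (E)-prop-1-en-1-ylboronic acid | C/C=C/B(O)O | starting material
9 | trimethyl[(7E,9E)-6,6-dimethylundeca-7,9-dien-1-yn-1-yl]silane | C[Si](C)(C)C#CCCCC(C)(C)/C=C/C=C/C | intermediate
10 | (7E,9E)-6,6-dimethylundeca-7,9-dien-1-yne | C#CCCCC(C)(C)/C=C/C=C/C | intermediate
11 | dimethyl[(1E,7E,9E)-2,6,6-trimethylundeca-1,7,9-trien-1-yl]alane | C[Al](C)/C=C(\C)CCCC(C)(C)/C=C/C=C/C | intermediate
12 | lithium butyl(dimethyl)[(1E,7E,9E)-2,6,6-trimethylundeca-1,7,9-trien-1-yl]alanate | [Li+].CCCC[Al-](C)(C)/C=C(\C)CCCC(C)(C)/C=C/C=C/C | intermediate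
13 | (2E,8E,10E)-3,7,7-trimethyldodeca-2,8,10-trien-1-ol | OC/C=C(\C)CCCC(C)(C)/C=C/C=C/C | intermediate
14 | (2E,8E,10E)-3,7,7-trimethyldodeca-2,8,10-trienal | O=C/C=C(\C)CCCC(C)(C)/C=C/C=C/C | intermediate
15 | (5S,8S,9S,10S)-drim-6-en-11-al = (1S,2S,4aS,8aS)-2,5,5,8a-tetramethyl-1,2,4a,5,6,7,8,8a-octahydronaphthalene-1-carbaldehyde | O=C[C@H]1[C@@H](C)C=C[C@H]2C(C)(C)CCC[C@]12C | intermediate
16 | (5S,8S,9S,10S)-drim-6-en-11-ol | OC[C@H]1[C@@H](C)C=C[C@H]2C(C)(C)CCC[C@]12C | intermediate
17 | (5S,8S,9S,10S)-11-(phenylsulfanyl)drim-6-ene | c1ccccc1SC[C@H]1[C@@H](C)C=C[C@H]2C(C)(C)CCC[C@]12C | intermediate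
18 | (5S,8S,9S,10S)-11-(phenylsulfonyl)drim-6-ene | O=S(=O)(c1ccccc1)C[C@H]1[C@@H](C)C=C[C@H]2C(C)(C)CCC[C@]12C | intermediate
19 | (5S,9S,10S)-11-(phenylsulfonyl)drim-7-ene | O=S(=O)(c1ccccc1)C[C@H]1C(C)=CC[C@H]2C(C)(C)CCC[C@]12C | intermediate
20 | (2E,6E)-1-bromo-3,7,11-trimethyldodeca-2,6,10-triene (farnesyl bromide) | CC(C)=CCC/C(C)=C/CC/C(C)=C/CBr | starting material
21 | 11-lithio-11-(phenylsulfonyl)drim-7-ene | [Li]C([C@H]1C(C)=CC[C@H]2C(C)(C)CCC[C@]12C)S(=O)(=O)c1ccccc1 | intermediate
22 | (5S,9S,10S)-11-(phenylsulfonyl)-11-[(2E,6E)-farnesyl]drim-7-ene, C11 epimers | CC(C)=CCC/C(C)=C/CC/C(C)=C/CC([C@H]1C(C)=CC[C@H]2C(C)(C)CCC[C@]12C)S(=O)(=O)c1ccccc1 | intermediate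
23 | (4aS,5S,8aS)-1,1,4a,6-tetramethyl-5-[(3E,7E)-4,8,12-trimethyltrideca-3,7,11-trien-1-yl]-1,2,3,4,4a,5,8,8a-octahydronaphthalene | CC(C)=CCC/C(C)=C/CC/C(C)=C/CC[C@H]1C(C)=CC[C@H]2C(C)(C)CCC[C@]12C | target

**Step count**

Total: 14 steps. Longest linear sequence: 14 steps (the route is fully linear; 20 is purchased).

**Steps most likely to fail, with fallbacks**

1. Step 8. The β,β-disubstituted dienophile may react too slowly at temperatures where the catalyst still controls the face. The enal geometry may be lost under the acidic catalyst. The endo/trans preference may be eroded by the C4β-methyl/C10-methyl contact that develops in the trans-fused transition state.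
 Fallback (auxiliary control in place of catalyst control; sets out from 14 and returns at 16): 14 is oxidised (NaClO2, NaH2PO4, 2-methylbut-2-ene, tBuOH–H2O; Pinnick oxidation) to (2E,8E,10E)-3,7,7-trimethyldodeca-2,8,10-trienoic acid F1. The acid is activated with pivaloyl chloride/Et3N as the mixed pivalic anhydride F2 (not isolated) and transferred to lithiated (S)-4-benzyl-1,3-oxazolidin-2-one to give (4S)-4-benzyl-3-[(2E,8E,10E)-3,7,7-trimethyldodeca-2,8,10-trienoyl]-1,3-oxazolidin-2-one F3. Me2AlCl (1.5 equiv, CH2Cl2, −30 °C) chelates both carbonyl groups, locks the s-cis enoyl unit and activates it strongly. The diene should then add in the endo mode to the face opposite to the benzyl group (the Si face of C9), giving (4S)-4-benzyl-3-[(5S,8S,9S,10S)-drim-6-en-11-oyl]-1,3-oxazolidin-2-one F4. Reductive cleavage with LiBH4/MeOH in THF at 0 °C gives 16 and returns the auxiliary.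

2. Step 12. The alkene may migrate past C7=C8 to the tetrasubstituted C8=C9 position, migrate towards C5 instead, or the reaction may stall.
 Fallback (alkene position fixed through a C7 ketone; sets out from 18 and returns at 19): hydroboration of 18 (BH3·THF, 0 °C → rt; then NaBO3·4H2O) should place boron on the α face at the less hindered C7 and give (5S,7α,8β,9S,10S)-7-hydroxy-11-(phenylsulfonyl)drimane F5. Dess–Martin oxidation gives 11-(phenylsulfonyl)driman-7-one F6. Tf2O with 2,6-di-tert-butyl-4-methylpyridine (CH2Cl2, 0 °C → rt) traps the more substituted enol as 11-(phenylsulfonyl)drim-7-en-7-yl trifluoromethanesulfonate F7. Pd(OAc)2/PPh3/HCO2H/Bu3N (DMF, 60 °C) replaces the triflate by hydrogen and gives 19.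

3. Step 10. Substitution at the β-branched, sterically screened C11 may be slow and incomplete.
 Fallback (C–S bond made by carbonyl addition in place of substitution; sets out from 15 and returns at 17, bypassing 16): 15 is treated with PhSH (2.2 equiv) and BF3·OEt2 (CH2Cl2, 0 °C) to give (5S,8S,9S,10S)-11,11-bis(phenylsulfanyl)drim-6-ene F8. One C–S bond is then cleaved homolytically with Bu3SnH (1.05 equiv) and AIBN (toluene, 80 °C) to give 17.

**Further compounds**

F1 | step 8 | (2E,8E,10E)-3,7,7-trimethyldodeca-2,8,10-trienoic acid | OC(=O)/C=C(\C)CCCC(C)(C)/C=C/C=C/C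
F2 | step 8 | pivalic (2E,8E,10E)-3,7,7-trimethyldodeca-2,8,10-trienoic anhydride | CC(C)(C)C(=O)OC(=O)/C=C(\C)CCCC(C)(C)/C=C/C=C/C
F3 | step 8 | (4S)-4-benzyl-3-[(2E,8E,10E)-3,7,7-trimethyldodeca-2,8,10-trienoyl]-1,3-oxazolidin-2-one | O=C(/C=C(\C)CCCC(C)(C)/C=C/C=C/C)N1C(=O)OC[C@@H]1Cc1ccccc1
F4 | step 8 | (4S)-4-benzyl-3-[(5S,8S,9S,10S)-drim-6-en-11-oyl]-1,3-oxazolidin-2-one | O=C([C@H]1[C@@H](C)C=C[C@H]2C(C)(C)CCC[C@]12C)N1C(=O)OC[C@@H]1Cc1ccccc1
F5 | step 12 | (5S,7α,8β,9S,10S)-7-hydroxy-11-(phenylsulfonyl)drimane | O=S(=O)(c1ccccc1)C[C@H]1[C@@H](C)[C@H](O)C[C@H]2C(C)(C)CCC[C@]12C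
F6 | step 12 | 11-(phenylsulfonyl)driman-7-one (C8 epimerisable) | O=S(=O)(c1ccccc1)C[C@H]1C(C)C(=O)C[C@H]2C(C)(C)CCC[C@]12C
F7 | step 12 | 11-(phenylsulfonyl)drim-7-en-7-yl trifluoromethanesulfonate | O=S(=O)(c1ccccc1)C[C@H]1C(C)=C(OS(=O)(=O)C(F)(F)F)C[C@H]2C(C)(C)CCC[C@]12C
F8 | step 10 | (5S,8S,9S,10S)-11,11-bis(phenylsulfanyl)drim-6-ene | c1ccccc1SC(Sc1ccccc1)[C@H]1[C@@H](C)C=C[C@H]2C(C)(C)CCC[C@]12C
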